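**Retrosynthetic overview**
- The caffeoyl ester C–O bond and the only stereocentre are made together, by amine-catalysed α-acyloxylation of an achiral 3-arylpropanal with the complete acid fragment (delivered as a mixed diacyl peroxide); CHO → CO2H oxidation and removal of five benzyl ethers finish the synthesis.
- Acid fragment: enol-ether C=C by Horner–Wadsworth–Emmons olefination, aryl O–C bond by rhodium-carbenoid O–H insertion into the 4-OH of a 3-O-benzyl caffeate, cinnamate C=C by Wittig olefination.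
- Aldehyde fragment: Heck arylation of allyl alcohol with a protected 4-bromocatechol.
- Rings: none is formed; the three benzene rings are bought and joined in the order ring B (central ring), ring A (enol-ether aryl, step 3), ring C (aryl-lactic acid part, step 7).

Assumption: 1, 2, 4, 6, 9, 10 and 12 are taken as catalogue chemicals; peracid 13 is not, so its one-step preparation is counted as step 6.

**Step 1**
Reactants: 1 3-(benzyloxy)-4-hydroxybenzaldehyde; 2 tert-butyl (triphenylphosphoranylidene)acetate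
Product: 3 tert-butyl (E)-3-[3-(benzyloxy)-4-hydroxyphenyl]prop-2-enoate
Conditions: toluene, 100 °C
Reagents that add atoms: none
Why: Wittig olefination with a stabilised ylide reacts only at the aldehyde, tolerates the free phenol and gives the (E)-cinnamate.

**Step 2**
Reactants: 3 tert-butyl (E)-3-[3-(benzyloxy)-4-hydroxyphenyl]prop-2-enoate; 4 methyl 2-diazo-2-(dimethoxyphosphoryl)acetate
Product: 5 tert-butyl (E)-3-{3-(benzyloxy)-4-[1-(dimethoxyphosphoryl)-2-methoxy-2-oxoethoxy]phenyl}prop-2-enoate (racemic)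
Conditions: Rh2(OAc)4 (2 mol %), toluene, 80 °C
Reagents that add atoms: none
Why: The electrophilic rhodium carbenoid from 4 inserts into the acidic phenol O–H (O–H insertion) much faster than it cyclopropanates the electron-poor cinnamate, giving the aryloxy phosphonoacetate, whose new centre is racemic and is erased in step 3.

**Step 3**
Reactants: 5 tert-butyl (E)-3-{3-(benzyloxy)-4-[1-(dimethoxyphosphoryl)-2-methoxy-2-oxoethoxy]phenyl}prop-2-enoate; 6 3,4-bis(benzyloxy)benzaldehyde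
Product: 7 methyl (Z)-2-{2-(benzyloxy)-4-[(E)-3-tert-butoxy-3-oxoprop-1-enyl]phenoxy}-3-[3,4-bis(benzyloxy)phenyl]prop-2-enoate
Conditions: NaH, THF, 0 °C → rt
Reagents that add atoms: none
Why: Horner–Wadsworth–Emmons olefination of the aryloxy phosphonoacetate with an aromatic aldehyde gives the α-aryloxycinnamate, the reversible addition funnelling to the more stable (Z)-isomer in which aryl and ester are trans, and the minor (E)-isomer is removed by chromatography.

**Step 4**
Reactants: 7 methyl (Z)-2-{2-(benzyloxy)-4-[(E)-3-tert-butoxy-3-oxoprop-1-enyl]phenoxy}-3-[3,4-bis(benzyloxy)phenyl]prop-2-enoate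
Product: 8 (E)-3-[3-(benzyloxy)-4-({(Z)-1-[3,4-bis(benzyloxy)phenyl]-3-methoxy-3-oxoprop-1-en-2-yl}oxy)phenyl]prop-2-enoic acid
Conditions: TFA/CH2Cl2 (1:4), 0 °C → rt
Reagents that add atoms: none
Why: Acidolysis of the tert-butyl ester (loss of isobutene) frees the cinnamic acid, while the methyl ester, the aryl benzyl ethers and the electron-poor enol ether survive short exposure to dilute TFA.

**Step 5**
Reactants: 9 1,2-bis(benzyloxy)-4-bromobenzene; 10 prop-2-en-1-ol
Product: 11 3-[3,4-bis(benzyloxy)phenyl]propanal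
Conditions: Pd(OAc)2 (3 mol %), Bu4NCl, NaHCO3, DMF, 90 °C
Reagents that add atoms: none
Why: Heck arylation of allyl alcohol under ligand-free Jeffery conditions adds the aryl–palladium species to the terminal carbon, and β-hydride elimination towards the carbinol carbon gives the enol and hence the 3-arylpropanal in one step.

**Step 6**
Reactants: 12 2,4,6-trichlorobenzoyl chloride
Product: 13 2,4,6-trichloroperoxybenzoic acid
Conditions: 30% aq. H2O2, NaOH, MgSO4, THF/H2O, 0 °C; then dil. H2SO4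
Reagents that add atoms: hydrogen peroxide, OO
Why: Perhydrolysis of an aroyl chloride by alkaline hydrogen peroxide (the way mCPBA is made) works because the hydroperoxide anion outcompetes hydroxide, and the two ortho chlorines hinder a second acylation to the diaroyl peroxide.

**Step 7**
Reactants: 8 (E)-3-[3-(benzyloxy)-4-({(Z)-1-[3,4-bis(benzyloxy)phenyl]-3-methoxy-3-oxoprop-1-en-2-yl}oxy)phenyl]prop-2-enoic acid; 13 2,4,6-trichloroperoxybenzoic acid; 11 3-[3,4-bis(benzyloxy)phenyl]propanal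
Product: 16 (R)-3-[3,4-bis(benzyloxy)phenyl]-2-{[(E)-3-[3-(benzyloxy)-4-({(Z)-1-[3,4-bis(benzyloxy)phenyl]-3-methoxy-3-oxoprop-1-en-2-yl}oxy)phenyl]prop-2-enoyl]oxy}propanoic acid, via mixed diacyl peroxide 14 (not isolated), via (R)-α-acyloxy aldehyde 15 (not isolated)
Conditions: N,N'-diisopropylcarbodiimide (1.0 equiv), CH2Cl2, −20 °C; then 2-methyl-2-butene (excess), 11 (1.5 equiv), (R)-2-(triphenylmethyl)pyrrolidine (20 mol %), hydroquinone (10 mol %), THF, −20 → 0 °C; then NaClO2, NaH2PO4, t-BuOH/H2O, 0 °C → rt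
Reagents that add atoms: sodium chlorite NaClO2, [Na+].[O-]Cl=O
Why: Proposed new method: a mixed "peroxy-Yamaguchi" diacyl peroxide serves as a chemoselective acyloxy-transfer reagent in enamine catalysis, in that carbodiimide coupling of acid 8 and peracid 13 (a known way to unsymmetrical diacyl peroxides) gives 14, whose peroxidic oxygen on the unhindered cinnamoyl side is attacked by the (E)-anti enamine of 11 from the face remote from the trityl group because 2,4,6-trichlorobenzoate (pKa about 1.5 against about 4.4 for the cinnamic acid) is the far better leaving group and its own oxygen and carbonyl are screened by two ortho chlorines, so the entire acyloxy group of 8 is delivered to C-2 and the (R) centre is set by the (R) catalyst, the closest known reaction type being the 2-tritylpyrrolidine- or diarylprolinol silyl ether-catalysed enantioselective α-benzoyloxylation of aldehydes by symmetrical dibenzoyl peroxide, and Pinnick oxidation in the same flask turns the configurationally labile α-acyloxy aldehyde 15 into the stable acid without touching the stereocentre.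

**Step 8**
Reactants: 16 (R)-3-[3,4-bis(benzyloxy)phenyl]-2-{[(E)-3-[3-(benzyloxy)-4-({(Z)-1-[3,4-bis(benzyloxy)phenyl]-3-methoxy-3-oxoprop-1-en-2-yl}oxy)phenyl]prop-2-enoyl]oxy}propanoic acid
Product: 17 (R)-3-(3,4-dihydroxyphenyl)-2-{[(E)-3-[4-({(Z)-1-(3,4-dihydroxyphenyl)-3-methoxy-3-oxoprop-1-en-2-yl}oxy)-3-hydroxyphenyl]prop-2-enoyl]oxy}propanoic acid (CNP0242322.1)
Conditions: BCl3 (12 equiv), C6HMe5 (15 equiv), CH2Cl2, −78 → −40 °C; then THF/H2O
Reagents that add atoms: none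
Why: Lewis-acid debenzylation by BCl3 at low temperature, in which pentamethylbenzene as a non-basic scavenger takes up each benzyl cation (Friedel–Crafts benzyl transfer), cleaves the five aryl benzyl ethers while the two esters, the free acid, both alkenes and the stereocentre are left untouched.

**Compound list**
1 | 3-(benzyloxy)-4-hydroxybenzaldehyde | O=Cc1ccc(O)c(OCc2ccccc2)c1 | starting material
2 | tert-butyl (triphenylphosphoranylidene)acetate | CC(C)(C)OC(=O)C=P(c1ccccc1)(c1ccccc1)c1ccccc1 | starting material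
3 | tert-butyl (E)-3-[3-(benzyloxy)-4-hydroxyphenyl]prop-2-enoate | CC(C)(C)OC(=O)/C=C/c1ccc(O)c(OCc2ccccc2)c1 | intermediate
4 | methyl 2-diazo-2-(dimethoxyphosphoryl)acetate | COC(=O)C(=[N+]=[N-])P(=O)(OC)OC | starting material
5 | tert-butyl (E)-3-{3-(benzyloxy)-4-[1-(dimethoxyphosphoryl)-2-methoxy-2-oxoethoxy]phenyl}prop-2-enoate (racemic) | COC(=O)C(Oc1ccc(/C=C/C(=O)OC(C)(C)C)cc1OCc1ccccc1)P(=O)(OC)OC | intermediate
6 | 3,4-bis(benzyloxy)benzaldehyde | O=Cc1ccc(OCc2ccccc2)c(OCc2ccccc2)c1 | starting material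
7 | methyl (Z)-2-{2-(benzyloxy)-4-[(E)-3-tert-butoxy-3-oxoprop-1-enyl]phenoxy}-3-[3,4-bis(benzyloxy)phenyl]prop-2-enoate | COC(=O)/C(=C/c1ccc(OCc2ccccc2)c(OCc2ccccc2)c1)Oc1ccc(/C=C/C(=O)OC(C)(C)C)cc1OCc1ccccc1 | intermediate
8 | (E)-3-[3-(benzyloxy)-4-({(Z)-1-[3,4-bis(benzyloxy)phenyl]-3-methoxy-3-oxoprop-1-en-2-yl}oxy)phenyl]prop-2-enoic acid | COC(=O)/C(=C/c1ccc(OCc2ccccc2)c(OCc2ccccc2)c1)Oc1ccc(/C=C/C(=O)O)cc1OCc1ccccc1 | intermediate
9 | 1,2-bis(benzyloxy)-4-bromobenzene | Brc1ccc(OCc2ccccc2)c(OCc2ccccc2)c1 | starting material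
10 | prop-2-en-1-ol (allyl alcohol) | C=CCO | starting material
11 | 3-[3,4-bis(benzyloxy)phenyl]propanal | O=CCCc1ccc(OCc2ccccc2)c(OCc2ccccc2)c1 | intermediate
12 | 2,4,6-trichlorobenzoyl chloride | O=C(Cl)c1c(Cl)cc(Cl)cc1Cl | starting material
13 | 2,4,6-trichloroperoxybenzoic acid | OOC(=O)c1c(Cl)cc(Cl)cc1Cl | intermediate
14 | (E)-3-[3-(benzyloxy)-4-({(Z)-1-[3,4-bis(benzyloxy)phenyl]-3-methoxy-3-oxoprop-1-en-2-yl}oxy)phenyl]prop-2-enoyl 2,4,6-trichlorobenzoyl peroxide | COC(=O)/C(=C/c1ccc(OCc2ccccc2)c(OCc2ccccc2)c1)Oc1ccc(/C=C/C(=O)OOC(=O)c2c(Cl)cc(Cl)cc2Cl)cc1OCc1ccccc1 | intermediate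
15 | (R)-1-[3,4-bis(benzyloxy)phenyl]-3-oxopropan-2-yl (E)-3-[3-(benzyloxy)-4-({(Z)-1-[3,4-bis(benzyloxy)phenyl]-3-methoxy-3-oxoprop-1-en-2-yl}oxy)phenyl]prop-2-enoate | COC(=O)/C(=C/c1ccc(OCc2ccccc2)c(OCc2ccccc2)c1)Oc1ccc(/C=C/C(=O)O[C@H](Cc2ccc(OCc3ccccc3)c(OCc3ccccc3)c2)C=O)cc1OCc1ccccc1 | intermediate
16 | (R)-3-[3,4-bis(benzyloxy)phenyl]-2-{[(E)-3-[3-(benzyloxy)-4-({(Z)-1-[3,4-bis(benzyloxy)phenyl]-3-methoxy-3-oxoprop-1-en-2-yl}oxy)phenyl]prop-2-enoyl]oxy}propanoic acid | COC(=O)/C(=C/c1ccc(OCc2ccccc2)c(OCc2ccccc2)c1)Oc1ccc(/C=C/C(=O)O[C@H](Cc2ccc(OCc3ccccc3)c(OCc3ccccc3)c2)C(=O)O)cc1OCc1ccccc1 | intermediate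
17 | (R)-3-(3,4-dihydroxyphenyl)-2-{[(E)-3-[4-({(Z)-1-(3,4-dihydroxyphenyl)-3-methoxy-3-oxoprop-1-en-2-yl}oxy)-3-hydroxyphenyl]prop-2-enoyl]oxy}propanoic acid (CNP0242322.1) | COC(=O)/C(=C/c1ccc(O)c(O)c1)Oc1ccc(/C=C/C(=O)O[C@H](Cc2ccc(O)c(O)c2)C(=O)O)cc1O | target

**Step count**
Total: 8 steps. Longest linear sequence: 6 steps (steps 1, 2, 3, 4, 7, 8).

**Three steps most likely to fail**

Step 7 (the proposed acyloxy transfer). The risks are attack at the wrong peroxidic oxygen, acylation or oxidation of the amine catalyst by 14, ionic rearrangement of 14, and partial racemisation of 15 before oxidation. The fallback uses known chemistry only; it sets out from aldehyde 11 and acid 8 and comes back to the route at acid 16. L-Proline-catalysed α-aminoxylation of 11 by nitrosobenzene (CHCl3, 4 °C) gives (R)-3-[3,4-bis(benzyloxy)phenyl]-2-[(phenylamino)oxy]propanal F1. This is oxidised without isolation (NaClO2, NaH2PO4, 2-methyl-2-butene) to (R)-3-[3,4-bis(benzyloxy)phenyl]-2-[(phenylamino)oxy]propanoic acid F2. Zn in AcOH cleaves the N–O bond to give (R)-3-[3,4-bis(benzyloxy)phenyl]-2-hydroxypropanoic acid F3. Separately, acid 8 is converted by (COCl)2 and catalytic DMF into (E)-3-[3-(benzyloxy)-4-({(Z)-1-[3,4-bis(benzyloxy)phenyl]-3-methoxy-3-oxoprop-1-en-2-yl}oxy)phenyl]prop-2-enoyl chloride F4, which O-acylates F3 (pyridine, CH2Cl2, 0 °C) to give 16.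

Step 3 (Horner–Wadsworth–Emmons). The risks are a hindered, fully substituted carbanion and an unfavourable Z/E ratio. The fallback sets out from phenol 3 and aldehyde 6 and comes back at enol ether 7. O-Alkylation of 3 by methyl bromoacetate (K2CO3, acetone) gives tert-butyl (E)-3-[3-(benzyloxy)-4-(2-methoxy-2-oxoethoxy)phenyl]prop-2-enoate F5. Its lithium enolate (LiN(SiMe3)2, THF, −78 °C) adds to 6 to give the aldol methyl 2-{2-(benzyloxy)-4-[(E)-3-tert-butoxy-3-oxoprop-1-enyl]phenoxy}-3-[3,4-bis(benzyloxy)phenyl]-3-hydroxypropanoate F6 as a diastereomer mixture. Mesylation (MsCl, Et3N) gives methyl 2-{2-(benzyloxy)-4-[(E)-3-tert-butoxy-3-oxoprop-1-enyl]phenoxy}-3-[3,4-bis(benzyloxy)phenyl]-3-(methylsulfonyloxy)propanoate F7, which is not isolated; E1cB elimination by DBU then gives 7 as the thermodynamic (Z)-isomer.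

Step 5 (Heck arylation of allyl alcohol). The risks are slow oxidative addition of the electron-rich aryl bromide and formation of the branched 2-arylpropanal. The fallback sets out from aldehyde 6 and comes back at aldehyde 11. Wittig reaction of 6 and (triphenylphosphoranylidene)acetaldehyde (toluene, 80 °C) gives (E)-3-[3,4-bis(benzyloxy)phenyl]prop-2-enal F8. Amine-catalysed transfer hydrogenation (Hantzsch ester, catalytic dibenzylammonium trifluoroacetate, THF, rt) reduces only the conjugated C=C and gives 11.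

**Further compounds**
F1 | step 7 | (R)-3-[3,4-bis(benzyloxy)phenyl]-2-[(phenylamino)oxy]propanal | c1ccc(NO[C@H](Cc2ccc(OCc3ccccc3)c(OCc3ccccc3)c2)C=O)cc1
F2 | step 7 | (R)-3-[3,4-bis(benzyloxy)phenyl]-2-[(phenylamino)oxy]propanoic acid | c1ccc(NO[C@H](Cc2ccc(OCc3ccccc3)c(OCc3ccccc3)c2)C(=O)O)cc1
F3 | step 7 | (R)-3-[3,4-bis(benzyloxy)phenyl]-2-hydroxypropanoic acid | O[C@H](Cc1ccc(OCc2ccccc2)c(OCc2ccccc2)c1)C(=O)O
F4 | step 7 | (E)-3-[3-(benzyloxy)-4-({(Z)-1-[3,4-bis(benzyloxy)phenyl]-3-methoxy-3-oxoprop-1-en-2-yl}oxy)phenyl]prop-2-enoyl chloride | COC(=O)/C(=C/c1ccc(OCc2ccccc2)c(OCc2ccccc2)c1)Oc1ccc(/C=C/C(=O)Cl)cc1OCc1ccccc1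
F5 | step 3 | tert-butyl (E)-3-[3-(benzyloxy)-4-(2-methoxy-2-oxoethoxy)phenyl]prop-2-enoate | COC(=O)COc1ccc(/C=C/C(=O)OC(C)(C)C)cc1OCc1ccccc1
F6 | step 3 | methyl 2-{2-(benzyloxy)-4-[(E)-3-tert-butoxy-3-oxoprop-1-enyl]phenoxy}-3-[3,4-bis(benzyloxy)phenyl]-3-hydroxypropanoate | COC(=O)C(Oc1ccc(/C=C/C(=O)OC(C)(C)C)cc1OCc1ccccc1)C(O)c1ccc(OCc2ccccc2)c(OCc2ccccc2)c1
F7 | step 3 | methyl 2-{2-(benzyloxy)-4-[(E)-3-tert-butoxy-3-oxoprop-1-enyl]phenoxy}-3-[3,4-bis(benzyloxy)phenyl]-3-(methylsulfonyloxy)propanoate | COC(=O)C(Oc1ccc(/C=C/C(=O)OC(C)(C)C)cc1OCc1ccccc1)C(OS(C)(=O)=O)c1ccc(OCc2ccccc2)c(OCc2ccccc2)c1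
F8 | step 5 | (E)-3-[3,4-bis(benzyloxy)phenyl]prop-2-enal | O=C/C=C/c1ccc(OCc2ccccc2)c(OCc2ccccc2)c1
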